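**Assumption:** the target has no stereocentre, and its biaryl axis (flanked only by OH, OH and a CH2 group) rotates freely at room temperature, so it is a single achiral compound and no stereocontrol is needed.

## Retrosynthetic overview

1. Target 17 ⇐ tetra-O-benzyl stilbene 15 by one hydrogenation (C=C saturation plus four O-benzyl hydrogenolyses).
2. 15 ⇐ α-arylcinnamic acid 14 (protodecarboxylation) ⇐ biaryl aldehyde 9 + arylacetic acid 11 by an intermolecular aldol-type (Perkin) condensation; this key step makes the C–C bond of the ethano bridge.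
3. 9 ⇐ bromoaldehyde 5 + arylboronate 8 (Suzuki–Miyaura coupling, biaryl bond).
4. 5 ⇐ 3-hydroxy-5-methoxybenzaldehyde 1 (bromination para to OMe while the phenol is masked as its acetate); 8 ⇐ bromohydroquinone 6; 11 ⇐ 3-hydroxyphenylacetic acid 10.
5. No ring is built: all three benzene rings are bought and joined in the order biaryl bond first, ethano bridge second.

## Route

Step 1
Reactants: 1 3-hydroxy-5-methoxybenzaldehyde
Product: 2 3-formyl-5-methoxyphenyl acetate
Conditions: Ac2O (1.2 equiv), Et3N (1.5 equiv), DMAP (5 mol%), CH2Cl2, 0 °C to rt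
Reagents that add atoms: acetic anhydride CC(=O)OC(C)=O
Why: DMAP-catalysed O-acetylation (nucleophilic acyl substitution) turns the strongly donating free OH into a weakly donating ester, so that the methoxy group alone directs the next step.

Step 2
Reactants: 2 3-formyl-5-methoxyphenyl acetate
Product: 3 2-bromo-3-formyl-5-methoxyphenyl acetate
Conditions: NBS (1.05 equiv), DMF, 0 °C to rt, dark
Reagents that add atoms: N-bromosuccinimide O=C1CCC(=O)N1Br
Why: Electrophilic aromatic bromination goes para to OMe, the strongest donor, which is C2 between CHO and OAc and the same site at which 3,5-dimethoxybenzaldehyde is brominated, because the acetoxy lone pair is tied up in the ester.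

Step 3
Reactants: 3 2-bromo-3-formyl-5-methoxyphenyl acetate
Product: 4 2-bromo-3-hydroxy-5-methoxybenzaldehyde
Conditions: K2CO3 (1.2 equiv), MeOH, 0 °C to rt, 30 min; then 1 M HCl
Reagents that add atoms: none
Why: Base-mediated transesterification (methanolysis) of an aryl acetate is fast at room temperature and leaves the aldehyde and the aryl bromide untouched.

Step 4
Reactants: 4 2-bromo-3-hydroxy-5-methoxybenzaldehyde
Product: 5 3-(benzyloxy)-2-bromo-5-methoxybenzaldehyde
Conditions: BnBr (1.2 equiv), K2CO3 (2 equiv), DMF, rt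
Reagents that add atoms: benzyl bromide BrCc1ccccc1
Why: Williamson ether synthesis on the acidic ortho-bromophenol installs a benzyl ether that survives every later step and is removed in the final hydrogenolysis.

Step 5
Reactants: 6 2-bromobenzene-1,4-diol (bromohydroquinone)
Product: 7 1,4-bis(benzyloxy)-2-bromobenzene
Conditions: BnBr (2.3 equiv), K2CO3 (3 equiv), DMF, 60 °C, N2
Reagents that add atoms: benzyl bromide BrCc1ccccc1
Why: Double Williamson etherification of both phenols under inert gas, which prevents air oxidation of the hydroquinone to the quinone.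

Step 6
Reactants: 7 1,4-bis(benzyloxy)-2-bromobenzene
Product: 8 2-[2,5-bis(benzyloxy)phenyl]-4,4,5,5-tetramethyl-1,3,2-dioxaborolane
Conditions: B2pin2 (1.2 equiv), Pd(dppf)Cl2 (3 mol%), KOAc (3 equiv), 1,4-dioxane, 90 °C
Reagents that add atoms: bis(pinacolato)diboron CC1(C)OB(OC1(C)C)B1OC(C)(C)C(C)(C)O1
Why: Miyaura borylation, in which zerovalent palladium inserts into the C–Br bond, acetate-assisted transmetalation with the diboron follows, and reductive elimination gives a stable, chromatographable pinacol boronate.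

Step 7
Reactants: 5 3-(benzyloxy)-2-bromo-5-methoxybenzaldehyde; 8 2-[2,5-bis(benzyloxy)phenyl]-4,4,5,5-tetramethyl-1,3,2-dioxaborolane
Product: 9 3-(benzyloxy)-2-[2,5-bis(benzyloxy)phenyl]-5-methoxybenzaldehyde
Conditions: Pd(OAc)2 (3 mol%), SPhos (6 mol%), K3PO4 (3 equiv), toluene/H2O (10:1), 100 °C; 1.3 equiv of 8
Reagents that add atoms: none
Why: Suzuki–Miyaura coupling, in which the ortho-formyl group speeds oxidative addition and the bulky biarylphosphine SPhos allows formation of the tri-ortho-substituted biaryl, whose axis is not configurationally stable.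

Step 8
Reactants: 10 3-hydroxyphenylacetic acid
Product: 11 2-[3-(benzyloxy)phenyl]acetic acid
Conditions: BnBr (1.3 equiv), KOH (3 equiv), EtOH/H2O (4:1), reflux; then 2 M HCl
Reagents that add atoms: benzyl bromide BrCc1ccccc1
Why: Williamson etherification of the dianion at the far more nucleophilic phenoxide, with any benzyl ester saponified in the same pot by the excess KOH.

Step 9
Reactants: 9 3-(benzyloxy)-2-[2,5-bis(benzyloxy)phenyl]-5-methoxybenzaldehyde; 11 2-[3-(benzyloxy)phenyl]acetic acid
Product: 14 (E)-3-{3-(benzyloxy)-2-[2,5-bis(benzyloxy)phenyl]-5-methoxyphenyl}-2-[3-(benzyloxy)phenyl]prop-2-enoic acid, via mixed anhydride 12 (not isolated), via beta-acetoxy acid 13 (not isolated)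
Conditions: Ac2O (5 equiv), Et3N (3 equiv), 120 °C, 12 h; then aq. HCl; 1.5 equiv of 11
Reagents that add atoms: none
Why: Perkin condensation, an intermolecular aldol-type condensation in which the enolate of the mixed anhydride adds to the non-enolisable aldehyde, acyl transfer gives the beta-acetoxy acid, and loss of acetic acid gives the favoured (E)-acid with the two aryl groups cis; no stereocentre remains.

Step 10
Reactants: 14 (E)-3-{3-(benzyloxy)-2-[2,5-bis(benzyloxy)phenyl]-5-methoxyphenyl}-2-[3-(benzyloxy)phenyl]prop-2-enoic acid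
Product: 15 (Z)-1-(benzyloxy)-2-[2,5-bis(benzyloxy)phenyl]-3-{2-[3-(benzyloxy)phenyl]ethenyl}-5-methoxybenzene
Conditions: Cu powder, quinoline, 200–210 °C, 2 h, N2
Reagents that add atoms: none
Why: Copper-mediated protodecarboxylation of an α-arylcinnamic acid proceeds through a vinylcopper species largely with retention to the (Z)-stilbene, and any (E)-isomer is equally useful because the double bond is hydrogenated next.

Step 11
Reactants: 15 (Z)-1-(benzyloxy)-2-[2,5-bis(benzyloxy)phenyl]-3-{2-[3-(benzyloxy)phenyl]ethenyl}-5-methoxybenzene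
Product: 17 2-{2-hydroxy-6-[2-(3-hydroxyphenyl)ethyl]-4-methoxyphenyl}benzene-1,4-diol, via saturated tetrabenzyl ether 16 (not isolated)
Conditions: H2 (1 atm), 10% Pd/C, EtOAc/MeOH (1:1), rt; filtered and concentrated under argon
Reagents that add atoms: none
Why: Heterogeneous catalytic hydrogenation saturates the stilbene double bond and then hydrogenolyses all four benzyl ethers in one operation, while the aryl methyl ether is inert and no stereocentre is created.

## Compound list

1 | 3-hydroxy-5-methoxybenzaldehyde | COc1cc(O)cc(C=O)c1 | starting material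
2 | 3-formyl-5-methoxyphenyl acetate | COc1cc(OC(C)=O)cc(C=O)c1 | intermediate
3 | 2-bromo-3-formyl-5-methoxyphenyl acetate | COc1cc(OC(C)=O)c(Br)c(C=O)c1 | intermediate
4 | 2-bromo-3-hydroxy-5-methoxybenzaldehyde | COc1cc(O)c(Br)c(C=O)c1 | intermediate
5 | 3-(benzyloxy)-2-bromo-5-methoxybenzaldehyde | COc1cc(OCc2ccccc2)c(Br)c(C=O)c1 | intermediate
6 | 2-bromobenzene-1,4-diol (bromohydroquinone) | Oc1ccc(O)c(Br)c1 | starting material
7 | 1,4-bis(benzyloxy)-2-bromobenzene | Brc1cc(OCc2ccccc2)ccc1OCc1ccccc1 | intermediate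
8 | 2-[2,5-bis(benzyloxy)phenyl]-4,4,5,5-tetramethyl-1,3,2-dioxaborolane | CC1(C)OB(OC1(C)C)c1cc(OCc2ccccc2)ccc1OCc1ccccc1 | intermediate
9 | 3-(benzyloxy)-2-[2,5-bis(benzyloxy)phenyl]-5-methoxybenzaldehyde | COc1cc(OCc2ccccc2)c(-c2cc(OCc3ccccc3)ccc2OCc2ccccc2)c(C=O)c1 | intermediate
10 | 3-hydroxyphenylacetic acid | OC(=O)Cc1cccc(O)c1 | starting material
11 | 2-[3-(benzyloxy)phenyl]acetic acid | OC(=O)Cc1cccc(OCc2ccccc2)c1 | intermediate
12 | acetic 2-[3-(benzyloxy)phenyl]acetic anhydride (mixed anhydride, formed in situ) | CC(=O)OC(=O)Cc1cccc(OCc2ccccc2)c1 | intermediate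
13 | 3-acetoxy-3-{3-(benzyloxy)-2-[2,5-bis(benzyloxy)phenyl]-5-methoxyphenyl}-2-[3-(benzyloxy)phenyl]propanoic acid (racemic diastereomer mixture, formed in situ) | CC(=O)OC(c1cc(OC)cc(OCc2ccccc2)c1-c1cc(OCc2ccccc2)ccc1OCc1ccccc1)C(C(=O)O)c1cccc(OCc2ccccc2)c1 | intermediate
14 | (E)-3-{3-(benzyloxy)-2-[2,5-bis(benzyloxy)phenyl]-5-methoxyphenyl}-2-[3-(benzyloxy)phenyl]prop-2-enoic acid | OC(=O)/C(=C/c1cc(OC)cc(OCc2ccccc2)c1-c1cc(OCc2ccccc2)ccc1OCc1ccccc1)c1cccc(OCc2ccccc2)c1 | intermediate
15 | (Z)-1-(benzyloxy)-2-[2,5-bis(benzyloxy)phenyl]-3-{2-[3-(benzyloxy)phenyl]ethenyl}-5-methoxybenzene | COc1cc(OCc2ccccc2)c(-c2cc(OCc3ccccc3)ccc2OCc2ccccc2)c(/C=C\c2cccc(OCc3ccccc3)c2)c1 | intermediate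
16 | 1-(benzyloxy)-2-[2,5-bis(benzyloxy)phenyl]-3-{2-[3-(benzyloxy)phenyl]ethyl}-5-methoxybenzene (formed in situ) | COc1cc(OCc2ccccc2)c(-c2cc(OCc3ccccc3)ccc2OCc2ccccc2)c(CCc2cccc(OCc3ccccc3)c2)c1 | intermediate
17 | 2-{2-hydroxy-6-[2-(3-hydroxyphenyl)ethyl]-4-methoxyphenyl}benzene-1,4-diol | COc1cc(O)c(-c2cc(O)ccc2O)c(CCc2cccc(O)c2)c1 | target

## Step count and risks

Total steps: 11. Longest linear sequence: 8 steps (steps 1, 2, 3, 4, 7, 9, 10, 11, from 1 to 17).

**Step 2 (regioselectivity of the bromination).** The position para to OMe is flanked by CHO and OAc, so bromination ortho to OMe could compete. The correct isomer is recognised by NOE from the OMe signal to two aromatic protons. The fallback sets out from phenol 1 and uses phenol-directed ortho-delivery instead of ester masking. NBS with 10 mol% i-Pr2NH in CH2Cl2 at 0 °C transfers bromine through the hydrogen-bonded N-bromoamine to the position ortho to the free OH that is also para to OMe. This gives 2-bromo-3-hydroxy-5-methoxybenzaldehyde 4 directly, and the route is rejoined at 4, before step 4. This detour makes no compound outside the list (F0).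

**Step 9 (Perkin condensation on a hindered ortho-aryl benzaldehyde).** If the equilibrium condensation stalls, the fallback is a stepwise directed aldol that sets out from acid 11 and aldehyde 9. Acid 11 is esterified (MeOH, cat. H2SO4, reflux) to methyl 2-[3-(benzyloxy)phenyl]acetate F1. LDA in THF at −78 °C converts this into the lithium enolate of methyl 2-[3-(benzyloxy)phenyl]acetate F2. Addition of aldehyde 9 and NH4Cl quench give methyl 3-{3-(benzyloxy)-2-[2,5-bis(benzyloxy)phenyl]-5-methoxyphenyl}-2-[3-(benzyloxy)phenyl]-3-hydroxypropanoate F3 as a diastereomer mixture. MsCl/Et3N in CH2Cl2 at 0 °C gives the mesylate methyl 3-{3-(benzyloxy)-2-[2,5-bis(benzyloxy)phenyl]-5-methoxyphenyl}-2-[3-(benzyloxy)phenyl]-3-(methylsulfonyloxy)propanoate F4. DBU in the same flask eliminates it to methyl (E)-3-{3-(benzyloxy)-2-[2,5-bis(benzyloxy)phenyl]-5-methoxyphenyl}-2-[3-(benzyloxy)phenyl]prop-2-enoate F5. LiOH in THF/MeOH/H2O at 60 °C followed by acidification gives acid 14, where the route is rejoined; any (Z)-isomer does not matter because the double bond is hydrogenated later.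

**Step 10 (decarboxylation at about 200 °C in the presence of four benzyl ethers).** If debenzylation or decomposition intervenes, the fallback sets out from acid 14 and removes the carboxyl group by a radical pathway at room temperature. Only the C=C bond is reduced first (H2 1 atm, Pd/C poisoned with Ph2S, EtOAc, rt), giving racemic 3-{3-(benzyloxy)-2-[2,5-bis(benzyloxy)phenyl]-5-methoxyphenyl}-2-[3-(benzyloxy)phenyl]propanoic acid F6. 2-Mercaptopyridine N-oxide, DCC and DMAP in CH2Cl2 in the dark convert it into the Barton ester 2-thioxopyridin-1(2H)-yl 3-{3-(benzyloxy)-2-[2,5-bis(benzyloxy)phenyl]-5-methoxyphenyl}-2-[3-(benzyloxy)phenyl]propanoate F7. Visible-light photolysis with t-BuSH in THF at rt (Barton reductive decarboxylation) gives the tetrabenzyl bibenzyl 16, which is here isolated. The route is rejoined at 16, and hydrogenolysis under the conditions of step 11 gives 17.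

## Further compounds

F0 | step 2 | none | none
F1 | step 9 | methyl 2-[3-(benzyloxy)phenyl]acetate | COC(=O)Cc1cccc(OCc2ccccc2)c1
F2 | step 9 | lithium enolate of methyl 2-[3-(benzyloxy)phenyl]acetate | [Li]OC(OC)=Cc1cccc(OCc2ccccc2)c1
F3 | step 9 | methyl 3-{3-(benzyloxy)-2-[2,5-bis(benzyloxy)phenyl]-5-methoxyphenyl}-2-[3-(benzyloxy)phenyl]-3-hydroxypropanoate (racemic diastereomer mixture) | COC(=O)C(c1cccc(OCc2ccccc2)c1)C(O)c1cc(OC)cc(OCc2ccccc2)c1-c1cc(OCc2ccccc2)ccc1OCc1ccccc1
F4 | step 9 | methyl 3-{3-(benzyloxy)-2-[2,5-bis(benzyloxy)phenyl]-5-methoxyphenyl}-2-[3-(benzyloxy)phenyl]-3-(methylsulfonyloxy)propanoate (racemic diastereomer mixture) | COC(=O)C(c1cccc(OCc2ccccc2)c1)C(OS(C)(=O)=O)c1cc(OC)cc(OCc2ccccc2)c1-c1cc(OCc2ccccc2)ccc1OCc1ccccc1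
F5 | step 9 | methyl (E)-3-{3-(benzyloxy)-2-[2,5-bis(benzyloxy)phenyl]-5-methoxyphenyl}-2-[3-(benzyloxy)phenyl]prop-2-enoate | COC(=O)/C(=C/c1cc(OC)cc(OCc2ccccc2)c1-c1cc(OCc2ccccc2)ccc1OCc1ccccc1)c1cccc(OCc2ccccc2)c1
F6 | step 10 | 3-{3-(benzyloxy)-2-[2,5-bis(benzyloxy)phenyl]-5-methoxyphenyl}-2-[3-(benzyloxy)phenyl]propanoic acid (racemic) | OC(=O)C(Cc1cc(OC)cc(OCc2ccccc2)c1-c1cc(OCc2ccccc2)ccc1OCc1ccccc1)c1cccc(OCc2ccccc2)c1
F7 | step 10 | 2-thioxopyridin-1(2H)-yl 3-{3-(benzyloxy)-2-[2,5-bis(benzyloxy)phenyl]-5-methoxyphenyl}-2-[3-(benzyloxy)phenyl]propanoate (racemic) | S=c1ccccn1OC(=O)C(Cc1cc(OC)cc(OCc2ccccc2)c1-c1cc(OCc2ccccc2)ccc1OCc1ccccc1)c1cccc(OCc2ccccc2)c1
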